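A small charge of G, 0.016 M, meets an equal charge of D in the flask, with Q at 0.0128 M. We follow f, the fraction of the G charge still there.

| flask | G | D | Q | remark | time |
|---|---|---|---|---|---|
| cedar | 0.016 M | 0.016 M | 0.0086 M | run made earlier |  |
| ash | 0.016 M | 0.016 M | 0.019 M | run made earlier |  |
| oak | 0.0080 M | 0.016 M | 0.0128 M | run made earlier |  |
| flask | 0.016 M | 0.0160 M | 0.0128 M |  | 15 h |

| run | time / h | G / % | X / % |
|---|---|---|---|
| cedar | 0.500 | 38.0 | 62.4 |
| cedar | 1.33 | 18.4 | 81.5 |
| cedar | 2.50 | 11.5 | 88.6 |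
| cedar | 4.00 | 7.7 | 88.3 |
| cedar | 5.00 | 6.6 | 90.8 |
| cedar | 8.00 | 5.7 | 91.5 |
| cedar | 10.0 | 4.0 | 89.4 |
| ash | 0.667 | 28.5 | 69.6 |
| ash | 1.00 | 20.3 | 78.7 |
| ash | 1.50 | 13.7 | 84.9 |
| ash | 2.50 | 9.0 | 90.8 |
| ash | 4.00 | 5.2 | 94.7 |
| ash | 6.00 | 3.8 | 95.4 |
| ash | 10.0 | 0.2 | 96.8 |
| oak | 0.833 | 11.2 | 87.7 |
| oak | 2.50 | 0 | 99.0 |
| oak | 4.00 | 0 | 97.6 |
| oak | 6.00 | 0 | 100.5 |
| oak | 10.0 | 0.4 | 100.3 |

(scatter of a reading: 1 percentage point)

- part of the G that has reacted at 15 h
- share of the unused D that is free and not bound as E, at 15 h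

- the earlier runs do not show how much of D is bound; that part of a forecast is a guess

If G and D are used one for one from equal charges, both fractions stay f and f falls at pace·f·f. This second-order rate integrates in closed form:

f = 1/(1 + pace·t), so pace = (1/f − 1)/t

Q comes first. At 2.50 h, the cedar reading gives 3.08 h⁻¹ and the ash reading 4.04 h⁻¹. By hand, a rate carried by Q in proportion would rise 2.21-fold from cedar to ash, but these two readings, with their scatter, give 1.31-fold. The flask's Q lies between the cedar and ash charges, so we take the mean, 3.56 h⁻¹, as the pace, the reciprocal of the time in which f falls to a half.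

Time comes next. At 10.0 h the line gives 2.73%, and the readings there are 4.0% in cedar and 0.2% in ash. At 15 h it leaves 1.84%, so by our reckoning 98.2% of the G has reacted.

The G charge comes last. Oak has half the G against the same D, which makes G the limiting reagent, and by hand it should fall faster than the line. It reads 11.2% at 0.833 h, less than the line's 25.2%. The flask has equal charges, so we keep the line for it.

The forecast says 97.5% for c, below our figure, and 40% for fr: “Free share of D = 1/(1 + KQ), about 40%. This is a weak guess.”

The flask gives 98.0% for c and 83.0% for fr, so fr stands 43 percentage points above the forecast.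

    G + D → X + L (k = 4.10 L mol⁻¹ min⁻¹)
    D + L ⇌ E, settled at all times (K = 96.0 L mol⁻¹)
    Q + L → J (k = 26.0 L mol⁻¹ min⁻¹)
    X + L → Z (k = 0.0270 L mol⁻¹ min⁻¹)

In this flask the midpoint of the G + D turnover up to 15 h lay at 0.274 h and that of Q + L at 0.342 h, and Q stood at 0% of its charge at 7.50 h. X + L ran on later, its midpoint at 8.51 h, with L at 0.00213 M and Z at 4.35% at 15.0 h. The G left in this flask at 15.0 h gives a pace of 3.32 h⁻¹, against our 3.56 h⁻¹. In the neighbour flask with Q at 0.032 M, the G left at 15.0 h gives a pace of 3.93 h⁻¹, with Q at 50.9% of its charge and >99.9% of its unused D free.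

Readings and results are simulated from invented constants.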